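## Retrosynthetic overview

1. Locants (drimane numbering): ring A = C1, C2, C3 (C=O), C4 (CMe2), C5, C10; ring B = C5–C10 with C7=C8; C11 = OCH2. The aryl ether O–C11 is disconnected first (Mitsunobu coupling of a bicyclic keto alcohol with purchased umbelliferone; no ring is formed there).
2. Enabling feature: in ring A the ketone carbon C3 is bonded directly to the gem-dimethyl quaternary carbon C4, which sits on the ring-fusion CH (C5). The C3–C4 bond is cut into a tertiary radical (isopropenyl group on C5 plus H•) and a nitrile carbon (2-cyanoethyl group on the quaternary C10).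
3. Ring A is closed on the finished ring B by an iron-hydride hydrogen-atom-transfer (HAT) radical addition to the nitrile. One operation gives the ring, the C3–C4 bond, the gem-dimethyl carbon and the ketone.
4. Ring B with all three stereocentres (C5, C9, C10) comes from one catalytic enantioselective Diels–Alder reaction of an (E)-silyloxymethyl diene with ethyl (E)-3-methyl-4-oxobut-2-enoate. The formyl group then becomes the cyanoethyl arm and the ester the isopropenyl arm.
5. Order of rings: coumarin (bought) → ring B (step 3) → ring A (step 8, the last ring closed).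

Key step: step 8

Assumption: the enantioface selection in step 3 is taken to follow the accepted model for α-substituted enals bound through the formyl group to this oxazaborolidinium ion; if the opposite sense were found, the (R)-configured catalyst would be used.

## Route

Step 1
Reactants: 1 (E)-3-methylpent-2-en-4-yn-1-ol
Product: 2 tert-butyl{[(E)-3-methylpent-2-en-4-yn-1-yl]oxy}diphenylsilane
Conditions: TBDPSCl, imidazole, DMF, 0 °C → rt
Reagents that add atoms: tert-butyl(chloro)diphenylsilane, CC(C)(C)[Si](Cl)(c1ccccc1)c1ccccc1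
Why: Imidazole-assisted silylation of a primary alcohol; the TBDPS ether is chosen because it should survive the Lewis acid, the Grignard reagents and the dilute aqueous acid of the later steps.

Step 2
Reactants: 2 tert-butyl{[(E)-3-methylpent-2-en-4-yn-1-yl]oxy}diphenylsilane
Product: 3 tert-butyl{[(E)-3-methylpenta-2,4-dien-1-yl]oxy}diphenylsilane
Conditions: H2 (1 atm), Pd/CaCO3 poisoned with Pb(OAc)2, quinoline, hexane, rt
Reagents that add atoms: none
Why: Semihydrogenation of the terminal alkyne over lead-poisoned palladium should stop at the vinyl group and leave the E-configured trisubstituted alkene untouched, giving a diene that can reach the s-cis conformation.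

Step 3
Reactants: 3 tert-butyl{[(E)-3-methylpenta-2,4-dien-1-yl]oxy}diphenylsilane; 4 ethyl (E)-3-methyl-4-oxobut-2-enoate
Product: 5 ethyl (1R,5R,6R)-5-{[(tert-butyldiphenylsilyl)oxy]methyl}-6-formyl-4,6-dimethylcyclohex-3-ene-1-carboxylate
Conditions: (S)-3,3-diphenyl-1-(o-tolyl)tetrahydro-1H,3H-pyrrolo[1,2-c][1,3,2]oxazaborole (20 mol %), Tf2NH (20 mol %), CH2Cl2, −78 → −20 °C
Reagents that add atoms: none
Why: Enantioselective Diels–Alder reaction of an α-substituted enal activated by a chiral oxazaborolidinium ion: the cation binds the formyl group, so the ester-bearing β-carbon joins the unsubstituted diene terminus and the methyl-bearing α-carbon the substituted one (ortho rule), the E geometry of 4 fixes formyl and ester trans (the later trans ring fusion), formyl-endo addition places CH2OSi cis to CHO, and the catalyst shields one enantioface, so all three stereocentres arise here.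

Step 4
Reactants: 5 ethyl (1R,5R,6R)-5-{[(tert-butyldiphenylsilyl)oxy]methyl}-6-formyl-4,6-dimethylcyclohex-3-ene-1-carboxylate; 6 diethyl (cyanomethyl)phosphonate
Product: 7 ethyl (1R,5R,6R)-5-{[(tert-butyldiphenylsilyl)oxy]methyl}-6-[(E)-2-cyanoethenyl]-4,6-dimethylcyclohex-3-ene-1-carboxylate
Conditions: NaH, THF, 0 °C → rt (anion formed before 5 is added)
Reagents that add atoms: none
Why: Horner–Wadsworth–Emmons olefination of a non-enolisable aldehyde on a quaternary carbon with the pre-formed phosphonate anion (no excess base, so the stereocentre α to the ester is safe); the alkene geometry is irrelevant because it is reduced next.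

Step 5
Reactants: 7 ethyl (1R,5R,6R)-5-{[(tert-butyldiphenylsilyl)oxy]methyl}-6-[(E)-2-cyanoethenyl]-4,6-dimethylcyclohex-3-ene-1-carboxylate
Product: 8 ethyl (1R,5R,6R)-5-{[(tert-butyldiphenylsilyl)oxy]methyl}-6-(2-cyanoethyl)-4,6-dimethylcyclohex-3-ene-1-carboxylate
Conditions: Cu(OAc)2 (5 mol %), Xantphos (5 mol %), (EtO)2MeSiH, t-BuOH, toluene, rt
Reagents that add atoms: none
Why: Conjugate reduction of the α,β-unsaturated nitrile by a phosphine-bound copper hydride (monovalent copper, formed from Cu(OAc)2 and the silane); the isolated trisubstituted alkene, the ester and the silyl ether should not react and no stereocentre is touched.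

Step 6
Reactants: 8 ethyl (1R,5R,6R)-5-{[(tert-butyldiphenylsilyl)oxy]methyl}-6-(2-cyanoethyl)-4,6-dimethylcyclohex-3-ene-1-carboxylate
Product: 10 3-[(1R,2R,6R)-6-acetyl-2-{[(tert-butyldiphenylsilyl)oxy]methyl}-1,3-dimethylcyclohex-3-en-1-yl]propanenitrile, via Weinreb amide 9 (not isolated)
Conditions: MeNHOMe·HCl, i-PrMgCl, THF, −20 °C; then MeMgBr, 0 °C; aq. NH4Cl
Reagents that add atoms: methylmagnesium bromide, C[Mg]Br
Why: Aminolysis of the ester by the magnesium amide of N,O-dimethylhydroxylamine, then Grignard addition to the N-methoxy-N-methylamide (ketone synthesis through the chelated tetrahedral intermediate), which at 0 °C should be much faster than addition to the aliphatic nitrile; the adjacent stereocentre is kept because the carbonyl stays masked until work-up.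

Step 7
Reactants: 10 3-[(1R,2R,6R)-6-acetyl-2-{[(tert-butyldiphenylsilyl)oxy]methyl}-1,3-dimethylcyclohex-3-en-1-yl]propanenitrile
Product: 11 3-[(1S,2R,6S)-2-{[(tert-butyldiphenylsilyl)oxy]methyl}-1,3-dimethyl-6-(prop-1-en-2-yl)cyclohex-3-en-1-yl]propanenitrile
Conditions: Ph3PCH3Br, KOt-Bu, THF, 0 °C → rt
Reagents that add atoms: methyltriphenylphosphonium bromide, C[P+](c1ccccc1)(c1ccccc1)c1ccccc1.[Br-]
Why: Wittig methylenation of the methyl ketone; any enolisation by the ylide should occur at the unhindered methyl side, so the adjacent ring stereocentre is retained (the descriptors change only through CIP priorities), and the nitrile is inert.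

Step 8
Reactants: 11 3-[(1S,2R,6S)-2-{[(tert-butyldiphenylsilyl)oxy]methyl}-1,3-dimethyl-6-(prop-1-en-2-yl)cyclohex-3-en-1-yl]propanenitrile
Product: 13 (4aS,5R,8aR)-5-{[(tert-butyldiphenylsilyl)oxy]methyl}-1,1,4a,6-tetramethyl-3,4,4a,5,8,8a-hexahydronaphthalen-2(1H)-one, via N–H ketimine 12 (not isolated)
Conditions: Fe(acac)3 (30 mol %), PhSiH3, EtOH, 60 °C, argon; then 1 M aq. HCl, THF, rt
Reagents that add atoms: water, O
Why: A trivalent iron hydride formed from Fe(acac)3 and PhSiH3 transfers a hydrogen atom to the CH2 terminus of the isopropenyl group (Markovnikov-selective HAT), the tertiary radical adds to the nitrile carbon, the iminyl radical is reduced by divalent iron and protonated by ethanol to ketimine 12, and aqueous acid hydrolyses 12 to the ketone. The closest known reaction type is the iron-mediated, HAT-initiated reductive cyclisation of alkenyl nitriles to α-quaternary cycloalkanones. Ring A is closed in a 6-exo-dig mode through the new C3–C4 bond, so one operation gives the ring, the quaternary gem-dimethyl carbon (its second methyl comes from the alkene CH2) and the ketone at its final oxidation level. No new stereocentre arises, since the new quaternary carbon carries two methyl groups; the three existing ones are untouched because the radical is exocyclic and the conditions are neutral, and the trans ring fusion follows from the trans arrangement of the two arms set in step 3. The step needs HAT to the 1,1-disubstituted alkene in preference to the trisubstituted ring alkene, which their large difference in HAT rate should secure, and cyclisation faster than reduction of the radical, which the vicinal diequatorial arms next to a quaternary carbon (Thorpe–Ingold effect) should favour.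

Step 9
Reactants: 13 (4aS,5R,8aR)-5-{[(tert-butyldiphenylsilyl)oxy]methyl}-1,1,4a,6-tetramethyl-3,4,4a,5,8,8a-hexahydronaphthalen-2(1H)-one
Product: 14 (4aS,5R,8aR)-5-(hydroxymethyl)-1,1,4a,6-tetramethyl-3,4,4a,5,8,8a-hexahydronaphthalen-2(1H)-one
Conditions: HF·pyridine, pyridine, THF, 0 °C → rt
Reagents that add atoms: none
Why: Fluoride cleavage of the silyl ether (Si–F bond formation) under buffered, non-basic conditions that should leave the ketone, the alkene and the stereocentres unchanged.

Step 10
Reactants: 14 (4aS,5R,8aR)-5-(hydroxymethyl)-1,1,4a,6-tetramethyl-3,4,4a,5,8,8a-hexahydronaphthalen-2(1H)-one; 15 7-hydroxy-2H-chromen-2-one (umbelliferone)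
Product: 16 7-{[(1R,4aR,8aS)-2,5,5,8a-tetramethyl-6-oxo-1,4,4a,5,6,7,8,8a-octahydronaphthalen-1-yl]methoxy}-2H-chromen-2-one
Conditions: PPh3, DIAD, THF, 0 °C → rt
Reagents that add atoms: none
Why: Mitsunobu etherification: the primary alcohol is activated as an alkoxyphosphonium ion and displaced by the acidic phenol at the non-stereogenic CH2 carbon, so no stereocentre is affected and no ring is formed.

## Compound list

1 | (E)-3-methylpent-2-en-4-yn-1-ol | C#C/C(C)=C/CO | starting material
2 | tert-butyl{[(E)-3-methylpent-2-en-4-yn-1-yl]oxy}diphenylsilane | C#C/C(C)=C/CO[Si](c1ccccc1)(c1ccccc1)C(C)(C)C | intermediate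
3 | tert-butyl{[(E)-3-methylpenta-2,4-dien-1-yl]oxy}diphenylsilane | C=C/C(C)=C/CO[Si](c1ccccc1)(c1ccccc1)C(C)(C)C | intermediate
4 | ethyl (E)-3-methyl-4-oxobut-2-enoate | CCOC(=O)/C=C(C)/C=O | starting material
5 | ethyl (1R,5R,6R)-5-{[(tert-butyldiphenylsilyl)oxy]methyl}-6-formyl-4,6-dimethylcyclohex-3-ene-1-carboxylate | CC1=CC[C@@H](C(=O)OCC)[C@@](C=O)(C)[C@@H]1CO[Si](c1ccccc1)(c1ccccc1)C(C)(C)C | intermediate
6 | diethyl (cyanomethyl)phosphonate | CCOP(=O)(CC#N)OCC | starting material
7 | ethyl (1R,5R,6R)-5-{[(tert-butyldiphenylsilyl)oxy]methyl}-6-[(E)-2-cyanoethenyl]-4,6-dimethylcyclohex-3-ene-1-carboxylate | CC1=CC[C@@H](C(=O)OCC)[C@@](/C=C/C#N)(C)[C@@H]1CO[Si](c1ccccc1)(c1ccccc1)C(C)(C)C | intermediate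
8 | ethyl (1R,5R,6R)-5-{[(tert-butyldiphenylsilyl)oxy]methyl}-6-(2-cyanoethyl)-4,6-dimethylcyclohex-3-ene-1-carboxylate | CC1=CC[C@@H](C(=O)OCC)[C@@](CCC#N)(C)[C@@H]1CO[Si](c1ccccc1)(c1ccccc1)C(C)(C)C | intermediate
9 | (1R,5R,6R)-5-{[(tert-butyldiphenylsilyl)oxy]methyl}-6-(2-cyanoethyl)-N-methoxy-N,4,6-trimethylcyclohex-3-ene-1-carboxamide | CC1=CC[C@@H](C(=O)N(C)OC)[C@@](CCC#N)(C)[C@@H]1CO[Si](c1ccccc1)(c1ccccc1)C(C)(C)C | intermediate
10 | 3-[(1R,2R,6R)-6-acetyl-2-{[(tert-butyldiphenylsilyl)oxy]methyl}-1,3-dimethylcyclohex-3-en-1-yl]propanenitrile | CC1=CC[C@@H](C(C)=O)[C@@](CCC#N)(C)[C@@H]1CO[Si](c1ccccc1)(c1ccccc1)C(C)(C)C | intermediate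
11 | 3-[(1S,2R,6S)-2-{[(tert-butyldiphenylsilyl)oxy]methyl}-1,3-dimethyl-6-(prop-1-en-2-yl)cyclohex-3-en-1-yl]propanenitrile | CC1=CC[C@@H](C(C)=C)[C@@](CCC#N)(C)[C@@H]1CO[Si](c1ccccc1)(c1ccccc1)C(C)(C)C | intermediate
12 | tert-butyl{[(1R,4aR,8aS)-6-imino-2,5,5,8a-tetramethyl-1,4,4a,5,6,7,8,8a-octahydronaphthalen-1-yl]methoxy}diphenylsilane | CC1=CC[C@H]2C(C)(C)C(=N)CC[C@]2(C)[C@@H]1CO[Si](c1ccccc1)(c1ccccc1)C(C)(C)C | intermediate
13 | (4aS,5R,8aR)-5-{[(tert-butyldiphenylsilyl)oxy]methyl}-1,1,4a,6-tetramethyl-3,4,4a,5,8,8a-hexahydronaphthalen-2(1H)-one | CC1=CC[C@H]2C(C)(C)C(=O)CC[C@]2(C)[C@@H]1CO[Si](c1ccccc1)(c1ccccc1)C(C)(C)C | intermediate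
14 | (4aS,5R,8aR)-5-(hydroxymethyl)-1,1,4a,6-tetramethyl-3,4,4a,5,8,8a-hexahydronaphthalen-2(1H)-one | CC1=CC[C@H]2C(C)(C)C(=O)CC[C@]2(C)[C@@H]1CO | intermediate
15 | 7-hydroxy-2H-chromen-2-one (umbelliferone) | O=c1ccc2ccc(O)cc2o1 | starting material
16 | 7-{[(1R,4aR,8aS)-2,5,5,8a-tetramethyl-6-oxo-1,4,4a,5,6,7,8,8a-octahydronaphthalen-1-yl]methoxy}-2H-chromen-2-one | CC1=CC[C@H]2C(C)(C)C(=O)CC[C@]2(C)[C@@H]1COc1ccc2ccc(=O)oc2c1 | target

## Step count and risks

Total step count: 10. Longest linear sequence: 10 steps (1 → 16).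

Steps most likely to fail:

Step 3. The two carbonyl groups of the dienophile may compete for the Lewis acid, which would erode the formyl-endo preference, the regiochemistry and the enantioface control. Fallback, setting out from 3 and 4 and returning at 5: the cycloaddition is run with the achiral Lewis acid Me2AlCl (CH2Cl2, −78 °C), which should give 5 as the racemate. The enantiomers are then separated by preparative chromatography on a chiral stationary phase; the unwanted ethyl (1S,5S,6S)-5-{[(tert-butyldiphenylsilyl)oxy]methyl}-6-formyl-4,6-dimethylcyclohex-3-ene-1-carboxylate F1 is discarded and 5 re-enters the route.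

Step 8. Addition of a tertiary radical to a nitrile is slow, so a second hydrogen transfer may reduce the radical to the isopropyl group before ring closure, and HAT to the ring alkene may start to compete. Fallback, setting out from 11 and returning at 13: the nitrile is reduced with DIBAL-H (toluene, −78 °C, then aqueous Rochelle salt) to 3-[(1S,2R,6S)-2-{[(tert-butyldiphenylsilyl)oxy]methyl}-1,3-dimethyl-6-(prop-1-en-2-yl)cyclohex-3-en-1-yl]propanal F2. The same iron-hydride initiation (Fe(acac)3, PhSiH3, EtOH, 60 °C) is then used in the alkene–carbonyl reductive cyclisation established for ketone acceptors, where radical addition to the carbonyl is much faster and the alkoxy radical is trapped by reduction. This should give (4aS,5R,8aR)-5-{[(tert-butyldiphenylsilyl)oxy]methyl}-1,1,4a,6-tetramethyl-1,2,3,4,4a,5,8,8a-octahydronaphthalen-2-ol F3 as a mixture of carbinol epimers, which Dess–Martin periodinane (CH2Cl2, rt) oxidises to 13.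

Step 6. Amide formation at the hindered ester may be incomplete, the Grignard reagents may attack the nitrile, and the centre α to the carbonyl may epimerise. Fallback, setting out from 8 and returning at 10: the ester is cleaved under neutral conditions with Me3SnOH (1,2-dichloroethane, 80 °C) to (1R,5R,6R)-5-{[(tert-butyldiphenylsilyl)oxy]methyl}-6-(2-cyanoethyl)-4,6-dimethylcyclohex-3-ene-1-carboxylic acid F4. The acid is converted with 1-chloro-N,N,2-trimethylprop-1-en-1-amine (CH2Cl2, 0 °C) into (1R,5R,6R)-5-{[(tert-butyldiphenylsilyl)oxy]methyl}-6-(2-cyanoethyl)-4,6-dimethylcyclohex-3-ene-1-carbonyl chloride F5, which Me2CuLi (THF, −78 °C) converts into 10; the cuprate should not touch the nitrile.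

Further compounds
F1 | step 3 | ethyl (1S,5S,6S)-5-{[(tert-butyldiphenylsilyl)oxy]methyl}-6-formyl-4,6-dimethylcyclohex-3-ene-1-carboxylate | CC1=CC[C@H](C(=O)OCC)[C@](C=O)(C)[C@H]1CO[Si](c1ccccc1)(c1ccccc1)C(C)(C)C
F2 | step 8 | 3-[(1S,2R,6S)-2-{[(tert-butyldiphenylsilyl)oxy]methyl}-1,3-dimethyl-6-(prop-1-en-2-yl)cyclohex-3-en-1-yl]propanal | CC1=CC[C@@H](C(C)=C)[C@@](CCC=O)(C)[C@@H]1CO[Si](c1ccccc1)(c1ccccc1)C(C)(C)C
F3 | step 8 | (4aS,5R,8aR)-5-{[(tert-butyldiphenylsilyl)oxy]methyl}-1,1,4a,6-tetramethyl-1,2,3,4,4a,5,8,8a-octahydronaphthalen-2-ol (both carbinol epimers) | CC1=CC[C@H]2C(C)(C)C(O)CC[C@]2(C)[C@@H]1CO[Si](c1ccccc1)(c1ccccc1)C(C)(C)C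
F4 | step 6 | (1R,5R,6R)-5-{[(tert-butyldiphenylsilyl)oxy]methyl}-6-(2-cyanoethyl)-4,6-dimethylcyclohex-3-ene-1-carboxylic acid | CC1=CC[C@@H](C(=O)O)[C@@](CCC#N)(C)[C@@H]1CO[Si](c1ccccc1)(c1ccccc1)C(C)(C)C
F5 | step 6 | (1R,5R,6R)-5-{[(tert-butyldiphenylsilyl)oxy]methyl}-6-(2-cyanoethyl)-4,6-dimethylcyclohex-3-ene-1-carbonyl chloride | CC1=CC[C@@H](C(=O)Cl)[C@@](CCC#N)(C)[C@@H]1CO[Si](c1ccccc1)(c1ccccc1)C(C)(C)C
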